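**Retrosynthetic overview**
1. 18 ⇐ 17: removal of three MOM ethers (last step).
2. 17 ⇐ 16: the O1–C2 bond. Ring C is the only ring made and is closed last, by an enantioselective oxa-Michael addition of a chalcone in which only the phenol beside the prenyl group is free.
3. 16 ⇐ 12 + 14: Claisen–Schmidt condensation; ring B comes from vanillin 13.
4. 12 ⇐ 10 ⇐ 9 ⇐ 7: aromatic Claisen rearrangement of a reverse-prenyl aryl ether places the prenyl group and uncovers that one phenol. 7 ⇐ 5 ⇐ 3 ⇐ 1: allyl cleavage/reduction gives the hydroxyethyl arm after C-allylation of ring A.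
5. Ring order: rings A and B are bought as arenes (1, 13); ring C is formed in step 9.

Assumption: the quinidine-derived squaramide is taken to give the 2S series; if it gives 2R, its quinine-derived pseudo-enantiomer is used in the same way.

**Step 1**
Reactants: 1 1-(2,4,6-trihydroxyphenyl)ethan-1-one; 2 3-bromoprop-1-ene (allyl bromide)
Product: 3 1-[2,4,6-trihydroxy-3-(prop-2-en-1-yl)phenyl]ethan-1-one
Conditions: allyl bromide (1.0 eq), 10% aq KOH, 0 °C → rt
Reagents that add atoms: allyl bromide (2), C=CCBr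
Why: C-alkylation of the ambident acylphloroglucinol anion in water, where hydrogen bonding to the phenoxide oxygens favours attack through carbon (the reaction type of the classical C-prenylation of this ketone); C3 and C5 are equivalent, so only one mono-C-allyl product can form.

**Step 2**
Reactants: 3 1-[2,4,6-trihydroxy-3-(prop-2-en-1-yl)phenyl]ethan-1-one; 4 chloro(methoxy)methane (MOMCl)
Product: 5 1-[2,6-dihydroxy-4-(methoxymethoxy)-3-(prop-2-en-1-yl)phenyl]ethan-1-one
Conditions: MOMCl (1.05 eq), K2CO3 (1.1 eq), acetone, 0 °C → rt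
Reagents that add atoms: chloromethyl methyl ether (4), COCCl
Why: Williamson-type O-alkylation of the phenoxide formed by one equivalent of base, which is the 4-OH (para to the acetyl group, most acidic), while the two ortho hydroxyls are held back by conjugation and hydrogen bonding to the carbonyl.

**Step 3**
Reactants: 5 1-[2,6-dihydroxy-4-(methoxymethoxy)-3-(prop-2-en-1-yl)phenyl]ethan-1-one
Product: 7 1-[2,6-dihydroxy-3-(2-hydroxyethyl)-4-(methoxymethoxy)phenyl]ethan-1-one, via arylacetaldehyde 6 (not isolated)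
Conditions: OsO4 (2 mol%), NaIO4 (4 eq), 2,6-lutidine, dioxane/H2O 3:1, rt; extract; then NaBH4, EtOH, −20 → 0 °C
Reagents that add atoms: sodium periodate, [Na+].[O-]I(=O)(=O)=O; OsO4 (catalytic oxygen relay), O=[Os](=O)(=O)=O
Why: Lemieux–Johnson oxidative cleavage of the only alkene, then hydride reduction of aldehyde 6 (present largely as its cyclic hemiacetal), while the 2,6-dihydroxyaryl methyl ketone, a vinylogous carboxylate under these conditions, is not reduced.

**Step 4**
Reactants: 7 1-[2,6-dihydroxy-3-(2-hydroxyethyl)-4-(methoxymethoxy)phenyl]ethan-1-one; 8 tert-butyl 2-methylbut-3-en-2-yl carbonate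
Product: 9 1-{2-hydroxy-3-(2-hydroxyethyl)-4-(methoxymethoxy)-6-[(2-methylbut-3-en-2-yl)oxy]phenyl}ethan-1-one
Conditions: Pd(PPh3)4 (5 mol%), 8 (1.1 eq), THF, 4 Å MS, 0 °C → rt
Reagents that add atoms: tert-butyl 2-methylbut-3-en-2-yl carbonate (8), CC(C)(C)OC(=O)OC(C)(C)C=C
Why: Tsuji–Trost O-allylation with a tertiary allyl carbonate (reverse prenylation of a phenol), in which the tert-butoxide released on decarboxylation makes the phenoxide and the bulky tertiary terminus of the π-prenyl palladium complex is taken by the 6-OH (free ortho position) and not by the 2-OH flanked by the hydroxyethyl chain, the 4-oxygen being blocked and the aliphatic OH too weakly acidic.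

**Step 5**
Reactants: 9 1-{2-hydroxy-3-(2-hydroxyethyl)-4-(methoxymethoxy)-6-[(2-methylbut-3-en-2-yl)oxy]phenyl}ethan-1-one; 4 chloro(methoxy)methane (MOMCl)
Product: 10 1-{3-(2-hydroxyethyl)-2,4-bis(methoxymethoxy)-6-[(2-methylbut-3-en-2-yl)oxy]phenyl}ethan-1-one
Conditions: NaH (1.1 eq), DMF, 0 °C; then MOMCl (1.1 eq)
Reagents that add atoms: chloromethyl methyl ether (4), COCCl
Why: Williamson O-alkylation of the sodium phenoxide, since one equivalent of hydride deprotonates only the remaining phenol (pKa about 10) and not the primary alcohol (pKa about 16).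

**Step 6**
Reactants: 10 1-{3-(2-hydroxyethyl)-2,4-bis(methoxymethoxy)-6-[(2-methylbut-3-en-2-yl)oxy]phenyl}ethan-1-one
Product: 12 1-[2-hydroxy-5-(2-hydroxyethyl)-4,6-bis(methoxymethoxy)-3-(3-methylbut-2-en-1-yl)phenyl]ethan-1-one, via ortho-dienone 11 (not isolated)
Conditions: PhMe, 120 °C, sealed tube
Reagents that add atoms: none
Why: Aromatic Claisen rearrangement ([3,3]-sigmatropic) of the 1,1-dimethylallyl aryl ether, which can only reach the one unsubstituted ortho carbon (the other bears the acetyl group), inverts the allyl unit to a normal prenyl group, and on tautomerisation of 11 frees exactly the phenol next to the prenyl group.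

**Step 7**
Reactants: 13 4-hydroxy-3-methoxybenzaldehyde (vanillin); 4 chloro(methoxy)methane (MOMCl)
Product: 14 3-methoxy-4-(methoxymethoxy)benzaldehyde
Conditions: MOMCl (1.2 eq), K2CO3 (1.5 eq), acetone, rt
Reagents that add atoms: chloromethyl methyl ether (4), COCCl
Why: Williamson O-alkylation of the vanillin phenoxide, so that the aldehyde is not deactivated as a phenoxide in the condensation that follows.

**Step 8**
Reactants: 12 1-[2-hydroxy-5-(2-hydroxyethyl)-4,6-bis(methoxymethoxy)-3-(3-methylbut-2-en-1-yl)phenyl]ethan-1-one; 14 3-methoxy-4-(methoxymethoxy)benzaldehyde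
Product: 16 (2E)-1-[2-hydroxy-5-(2-hydroxyethyl)-4,6-bis(methoxymethoxy)-3-(3-methylbut-2-en-1-yl)phenyl]-3-[3-methoxy-4-(methoxymethoxy)phenyl]prop-2-en-1-one, via aldol adduct 15 (not isolated)
Conditions: KOH (50% aq, 10 eq), EtOH, rt, 36 h; AcOH to pH 6 at 0 °C
Reagents that add atoms: none
Why: Claisen–Schmidt condensation (aldol addition, then E1cB dehydration of 15) gives the E-enone, which in strong base is held as the open 2′-phenoxide and is released as the chalcone on cold neutralisation.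

**Step 9**
Reactants: 16 (2E)-1-[2-hydroxy-5-(2-hydroxyethyl)-4,6-bis(methoxymethoxy)-3-(3-methylbut-2-en-1-yl)phenyl]-3-[3-methoxy-4-(methoxymethoxy)phenyl]prop-2-en-1-one
Product: 17 (2S)-6-(2-hydroxyethyl)-2-[3-methoxy-4-(methoxymethoxy)phenyl]-5,7-bis(methoxymethoxy)-8-(3-methylbut-2-en-1-yl)-2,3-dihydro-4H-chromen-4-one
Conditions: quinidine-derived squaramide 3-{[3,5-bis(trifluoromethyl)phenyl]amino}-4-{[(9R)-6′-methoxycinchonan-9-yl]amino}cyclobut-3-ene-1,2-dione (10 mol%), PhMe, 4 Å MS, 0 °C → rt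
Reagents that add atoms: none
Why: Proposed new method: a cinchona amine–squaramide-catalysed 6-endo-trig oxa-Michael ring closure of an α-unsubstituted 2′-hydroxychalcone, in which the quinuclidine nitrogen deprotonates the single free phenol (the one beside the prenyl group, so O1–C2 can form only on that side), the two squaramide N–H bonds hold the ketone oxygen together with the neighbouring 6′-OCH2OCH3 oxygen (a two-point acceptor standing in for the β-keto ester of the known substrates) and stabilise the developing enolate, the 2′,6′-disubstitution twists the aryl ketone so that the phenoxide lies over C-β, and the ammonium ion then protonates C-α; attack on the Si face of C-β within the chiral ion pair gives 2S, and because the tertiary amine cannot deprotonate C3–H of 17 the closure is not reversed; closest known reaction type: cinchona-thiourea-catalysed asymmetric oxa-Michael cyclisation of α-alkoxycarbonyl-activated 2′-hydroxychalcones to flavanones.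

**Step 10**
Reactants: 17 (2S)-6-(2-hydroxyethyl)-2-[3-methoxy-4-(methoxymethoxy)phenyl]-5,7-bis(methoxymethoxy)-8-(3-methylbut-2-en-1-yl)-2,3-dihydro-4H-chromen-4-one
Product: 18 (2S)-5,7-dihydroxy-2-(4-hydroxy-3-methoxyphenyl)-6-(2-hydroxyethyl)-8-(3-methylbut-2-en-1-yl)-2,3-dihydro-4H-chromen-4-one (laxiflorin)
Conditions: HCl (3 M aq)/MeOH 1:5, rt → 40 °C
Reagents that add atoms: none
Why: Acid-catalysed acetal exchange with methanol removes the three aryl MOM ethers, while C2 is untouched (no base, so no retro-oxa-Michael opening) and mild acid leaves the prenyl group uncyclised, as in deprotections of MOM-protected prenylflavonoids.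

**Compound list**
1 | 1-(2,4,6-trihydroxyphenyl)ethan-1-one | CC(=O)c1c(O)cc(O)cc1O | starting material
2 | 3-bromoprop-1-ene (allyl bromide) | C=CCBr | starting material
3 | 1-[2,4,6-trihydroxy-3-(prop-2-en-1-yl)phenyl]ethan-1-one | CC(=O)c1c(O)cc(O)c(CC=C)c1O | intermediate
4 | chloro(methoxy)methane (MOMCl) | COCCl | starting material
5 | 1-[2,6-dihydroxy-4-(methoxymethoxy)-3-(prop-2-en-1-yl)phenyl]ethan-1-one | CC(=O)c1c(O)cc(OCOC)c(CC=C)c1O | intermediate
6 | 2-[3-acetyl-2,4-dihydroxy-6-(methoxymethoxy)phenyl]acetaldehyde | CC(=O)c1c(O)cc(OCOC)c(CC=O)c1O | intermediate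
7 | 1-[2,6-dihydroxy-3-(2-hydroxyethyl)-4-(methoxymethoxy)phenyl]ethan-1-one | CC(=O)c1c(O)cc(OCOC)c(CCO)c1O | intermediate
8 | tert-butyl 2-methylbut-3-en-2-yl carbonate | CC(C)(C)OC(=O)OC(C)(C)C=C | starting material
9 | 1-{2-hydroxy-3-(2-hydroxyethyl)-4-(methoxymethoxy)-6-[(2-methylbut-3-en-2-yl)oxy]phenyl}ethan-1-one | CC(=O)c1c(OC(C)(C)C=C)cc(OCOC)c(CCO)c1O | intermediate
10 | 1-{3-(2-hydroxyethyl)-2,4-bis(methoxymethoxy)-6-[(2-methylbut-3-en-2-yl)oxy]phenyl}ethan-1-one | CC(=O)c1c(OC(C)(C)C=C)cc(OCOC)c(CCO)c1OCOC | intermediate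
11 | 2-acetyl-4-(2-hydroxyethyl)-3,5-bis(methoxymethoxy)-6-(3-methylbut-2-en-1-yl)cyclohexa-2,4-dien-1-one | CC(=O)C1=C(OCOC)C(CCO)=C(OCOC)C(CC=C(C)C)C1=O | intermediate
12 | 1-[2-hydroxy-5-(2-hydroxyethyl)-4,6-bis(methoxymethoxy)-3-(3-methylbut-2-en-1-yl)phenyl]ethan-1-one | CC(=O)c1c(O)c(CC=C(C)C)c(OCOC)c(CCO)c1OCOC | intermediate
13 | 4-hydroxy-3-methoxybenzaldehyde (vanillin) | COc1cc(C=O)ccc1O | starting material
14 | 3-methoxy-4-(methoxymethoxy)benzaldehyde | COCOc1ccc(C=O)cc1OC | intermediate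
15 | 3-hydroxy-1-[2-hydroxy-5-(2-hydroxyethyl)-4,6-bis(methoxymethoxy)-3-(3-methylbut-2-en-1-yl)phenyl]-3-[3-methoxy-4-(methoxymethoxy)phenyl]propan-1-one | COCOc1ccc(C(O)CC(=O)c2c(O)c(CC=C(C)C)c(OCOC)c(CCO)c2OCOC)cc1OC | intermediate
16 | (2E)-1-[2-hydroxy-5-(2-hydroxyethyl)-4,6-bis(methoxymethoxy)-3-(3-methylbut-2-en-1-yl)phenyl]-3-[3-methoxy-4-(methoxymethoxy)phenyl]prop-2-en-1-one | COCOc1ccc(/C=C/C(=O)c2c(O)c(CC=C(C)C)c(OCOC)c(CCO)c2OCOC)cc1OC | intermediate
17 | (2S)-6-(2-hydroxyethyl)-2-[3-methoxy-4-(methoxymethoxy)phenyl]-5,7-bis(methoxymethoxy)-8-(3-methylbut-2-en-1-yl)-2,3-dihydro-4H-chromen-4-one | COc1cc([C@@H]2CC(=O)c3c(OCOC)c(CCO)c(OCOC)c(CC=C(C)C)c3O2)ccc1OCOC | intermediate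
18 | (2S)-5,7-dihydroxy-2-(4-hydroxy-3-methoxyphenyl)-6-(2-hydroxyethyl)-8-(3-methylbut-2-en-1-yl)-2,3-dihydro-4H-chromen-4-one (laxiflorin) | COc1cc([C@@H]2CC(=O)c3c(O)c(CCO)c(O)c(CC=C(C)C)c3O2)ccc1O | target

**Step count and risks**
Total step count: 10. Longest linear sequence: 9 (steps 1–6, 8, 9, 10); step 7 is the side branch.

The three steps most likely to fail:

Step 9 (the proposed ring closure; risk: slow turnover or low enantiomeric excess on this hindered, unactivated enone). The fallback uses known chemistry. It sets out from 16: NaOAc in EtOH at reflux closes the ring without stereocontrol to the racemic 6-(2-hydroxyethyl)-2-[3-methoxy-4-(methoxymethoxy)phenyl]-5,7-bis(methoxymethoxy)-8-(3-methylbut-2-en-1-yl)-2,3-dihydro-4H-chromen-4-one F1. Preparative supercritical-fluid chromatography on an amylose tris(3,5-dimethylphenylcarbamate) phase then separates F1 into 17, where the route is rejoined, and the (2R)-enantiomer F2. F2 is opened again to 16 with KOH in EtOH and recycled.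

Step 4 (risk: the hydrogen-bonded phenol reacts sluggishly with the π-prenyl palladium complex, the linear ether forms, or the 2-OH competes; the tertiary ether may also lose isoprene in step 6). The fallback sets out from 7. Plain O-allylation (allyl bromide 2, K2CO3, acetone, reflux) gives 1-[2-hydroxy-3-(2-hydroxyethyl)-4-(methoxymethoxy)-6-(prop-2-en-1-yloxy)phenyl]ethan-1-one F3. NaH and MOMCl 4 give 1-[3-(2-hydroxyethyl)-2,4-bis(methoxymethoxy)-6-(prop-2-en-1-yloxy)phenyl]ethan-1-one F4. A thermal Claisen rearrangement (PhNEt2, 190 °C) gives 1-[2-hydroxy-5-(2-hydroxyethyl)-4,6-bis(methoxymethoxy)-3-(prop-2-en-1-yl)phenyl]ethan-1-one F5. Cross-metathesis with 2-methylbut-2-ene (second-generation Grubbs catalyst, RuCl2(=CHPh)(H2IMes)(PCy3), CH2Cl2, 40 °C) then turns the allyl group into prenyl and comes back to the route at 12.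

Step 1 (risk: low yield through O-allylation and double C-allylation, which also makes step 2 less clean). The fallback sets out from 1. MOMCl 4 and K2CO3 in acetone give 1-[2,6-dihydroxy-4-(methoxymethoxy)phenyl]ethan-1-one F6. Allyl bromide 2 and K2CO3 in acetone give the mono-allyl ether 1-[2-hydroxy-4-(methoxymethoxy)-6-(prop-2-en-1-yloxy)phenyl]ethan-1-one F7. A Claisen rearrangement (PhNEt2, 190 °C) moves the allyl group to the neighbouring ring carbon and comes back to the route at 5.

**Further compounds**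
F1 | step 9 | racemic 6-(2-hydroxyethyl)-2-[3-methoxy-4-(methoxymethoxy)phenyl]-5,7-bis(methoxymethoxy)-8-(3-methylbut-2-en-1-yl)-2,3-dihydro-4H-chromen-4-one | COc1cc(C2CC(=O)c3c(OCOC)c(CCO)c(OCOC)c(CC=C(C)C)c3O2)ccc1OCOC
F2 | step 9 | (2R)-6-(2-hydroxyethyl)-2-[3-methoxy-4-(methoxymethoxy)phenyl]-5,7-bis(methoxymethoxy)-8-(3-methylbut-2-en-1-yl)-2,3-dihydro-4H-chromen-4-one | COc1cc([C@H]2CC(=O)c3c(OCOC)c(CCO)c(OCOC)c(CC=C(C)C)c3O2)ccc1OCOC
F3 | step 4 | 1-[2-hydroxy-3-(2-hydroxyethyl)-4-(methoxymethoxy)-6-(prop-2-en-1-yloxy)phenyl]ethan-1-one | CC(=O)c1c(OCC=C)cc(OCOC)c(CCO)c1O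
F4 | step 4 | 1-[3-(2-hydroxyethyl)-2,4-bis(methoxymethoxy)-6-(prop-2-en-1-yloxy)phenyl]ethan-1-one | CC(=O)c1c(OCC=C)cc(OCOC)c(CCO)c1OCOC
F5 | step 4 | 1-[2-hydroxy-5-(2-hydroxyethyl)-4,6-bis(methoxymethoxy)-3-(prop-2-en-1-yl)phenyl]ethan-1-one | CC(=O)c1c(O)c(CC=C)c(OCOC)c(CCO)c1OCOC
F6 | step 1 | 1-[2,6-dihydroxy-4-(methoxymethoxy)phenyl]ethan-1-one | CC(=O)c1c(O)cc(OCOC)cc1O
F7 | step 1 | 1-[2-hydroxy-4-(methoxymethoxy)-6-(prop-2-en-1-yloxy)phenyl]ethan-1-one | CC(=O)c1c(O)cc(OCOC)cc1OCC=C
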